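**Plan**
- Retrosynthesis: the 2'-O-methyl group and the two free phenols at C7 and C4' are traced back to a 2'-phenol and two methoxymethyl ethers. The aryl–prenyl bonds C6–CH2 and C3'–CH2 are then cut back to 1,1-dimethylallyl ethers on O5 and O2', and these to 1,1-dimethylpropargyl ethers. Ring C is opened at C3–C4 (acyl anion plus ketone) and at O1–C2 (phenoxide plus bromoketone).
- Forward: ring A aldehyde 4 and ring B bromoketone 9 are joined through O1–C2. Ring C (the only ring built) closes by a carbene-catalysed benzoin reaction that forms C3–C4. Both alkynes are semihydrogenated, both allyl groups move from O to C in one operation, and 2'-O-methylation and acetal cleavage finish the route.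
- Stereochemistry: the single stereocentre C3 (R) is set in the benzoin closure by a chiral triazolylidene, which must add the acyl anion equivalent to the Si face of the ketone. C3 is quaternary, has no enolisable hydrogen, and is carried unchanged.
- Enabling feature: O5 on ring A has one open ortho carbon, C6 (the other is the ring-fusion carbon C4a). O2' on ring B has one open ortho carbon, C3' (the other is C1', which carries C3). Each prenyl group sits exactly where a [3,3] shift from the neighbouring oxygen can end productively.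

Key step: step 9

Assumption: isoflavanone numbering is used throughout (O1, C2, C3, C4=O, C4a–C8a in ring A, C1'–C6' in ring B); the enantiomer of the aminoindanol triazolium salt that delivers the (R)-ketol is fixed in a first run, both mirror-image forms of cis-1-amino-2-indanol being commercial.

**Step 1**
Reactants: 1 2,4,6-trihydroxybenzaldehyde
Product: 2 2,6-dihydroxy-4-(methoxymethoxy)benzaldehyde
Conditions: MOMCl (1.05 equiv), i-Pr2NEt (1.2 equiv), CH2Cl2/THF, −10 to 0 °C
Reagents that add atoms: chloromethyl methyl ether, COCCl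
Why: The 4-hydroxyl, para to the formyl group, is the most acidic and the least hindered, and it is not tied up in a hydrogen bond to the aldehyde, so one equivalent of the chloromethyl ether should alkylate it first (Williamson-type O-alkylation giving the mixed acetal).

**Step 2**
Reactants: 2 2,6-dihydroxy-4-(methoxymethoxy)benzaldehyde; 3 3-chloro-3-methylbut-1-yne
Product: 4 2-hydroxy-4-(methoxymethoxy)-6-[(2-methylbut-3-yn-2-yl)oxy]benzaldehyde
Conditions: 3 (1.2 equiv), DBU (1.3 equiv), CuCl2·2H2O (1 mol %), MeCN, 0 °C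
Reagents that add atoms: none
Why: Copper-catalysed propargylic etherification of a phenoxide with a tertiary propargylic chloride; the two ortho hydroxyls of 2 are equivalent, and after the first has reacted the second locks into the hydrogen bond to the formyl oxygen, so mono-alkylation should prevail.

**Step 3**
Reactants: 5 2,4-dihydroxyacetophenone
Product: 6 1-[2-hydroxy-4-(methoxymethoxy)phenyl]ethanone
Conditions: MOMCl (1.1 equiv), K2CO3, acetone, 23 °C
Reagents that add atoms: chloromethyl methyl ether, COCCl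
Why: Williamson-type O-alkylation at the free 4-hydroxyl; the 2-hydroxyl is held in the six-membered hydrogen bond to the acetyl group and should not react under carbonate at room temperature.

**Step 4**
Reactants: 6 1-[2-hydroxy-4-(methoxymethoxy)phenyl]ethanone; 3 3-chloro-3-methylbut-1-yne
Product: 7 1-[4-(methoxymethoxy)-2-[(2-methylbut-3-yn-2-yl)oxy]phenyl]ethanone
Conditions: 3 (2 equiv), DBU (2.2 equiv), CuCl2·2H2O (2 mol %), MeCN, 0 to 23 °C
Reagents that add atoms: none
Why: The same copper-catalysed propargylic etherification, here driven onto the chelated phenol by an excess of the amidine base, which breaks the hydrogen bond, and of the chloride.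

**Step 5**
Reactants: 7 1-[4-(methoxymethoxy)-2-[(2-methylbut-3-yn-2-yl)oxy]phenyl]ethanone
Product: 9 2-bromo-1-[4-(methoxymethoxy)-2-[(2-methylbut-3-yn-2-yl)oxy]phenyl]ethanone, via trimethylsilyl enol ether 8 (not isolated)
Conditions: LiN(SiMe3)2 (1.05 equiv), Me3SiCl, THF, −78 °C; crude 8, then NBS, THF, −78 to 0 °C
Reagents that add atoms: N-bromosuccinimide, O=C1CCC(=O)N1Br; chlorotrimethylsilane, C[Si](C)(C)Cl (silicon present only in 8)
Why: Kinetic deprotonation of the methyl ketone (more acidic than the alkyne C–H) and O-silylation give the enol ether, whose bromination by NBS is far faster than attack on the alkyne or on the alkoxyarene (α-bromination of a ketone through its silyl enol ether), and no acid is set free that could harm the acetal or the tertiary ether.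

**Step 6**
Reactants: 4 2-hydroxy-4-(methoxymethoxy)-6-[(2-methylbut-3-yn-2-yl)oxy]benzaldehyde; 9 2-bromo-1-[4-(methoxymethoxy)-2-[(2-methylbut-3-yn-2-yl)oxy]phenyl]ethanone
Product: 10 4-(methoxymethoxy)-2-[2-[4-(methoxymethoxy)-2-[(2-methylbut-3-yn-2-yl)oxy]phenyl]-2-oxoethoxy]-6-[(2-methylbut-3-yn-2-yl)oxy]benzaldehyde
Conditions: K2CO3 (1.5 equiv), acetone, 23 °C
Reagents that add atoms: none
Why: Williamson ether synthesis by SN2 displacement on the activated primary α-bromoketone, which should proceed at room temperature, below the point at which Rap–Stoermer aldol condensation to a 2-aroylbenzofuran sets in.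

**Step 7**
Reactants: 10 4-(methoxymethoxy)-2-[2-[4-(methoxymethoxy)-2-[(2-methylbut-3-yn-2-yl)oxy]phenyl]-2-oxoethoxy]-6-[(2-methylbut-3-yn-2-yl)oxy]benzaldehyde
Product: 11 (3R)-3-hydroxy-7-(methoxymethoxy)-3-[4-(methoxymethoxy)-2-[(2-methylbut-3-yn-2-yl)oxy]phenyl]-5-[(2-methylbut-3-yn-2-yl)oxy]chroman-4-one
Conditions: cis-2-(pentafluorophenyl)-5a,10b-dihydro-4H,6H-indeno[2,1-b][1,2,4]triazolo[4,3-d][1,4]oxazin-2-ium tetrafluoroborate (15 mol %, enantiomer giving (R)-11), Et3N (15 mol %), PhMe, 23 °C
Reagents that add atoms: none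
Why: Intramolecular crossed aldehyde–ketone benzoin reaction under N-heterocyclic carbene catalysis, in which the Breslow intermediate formed at the aldehyde adds 6-exo-trig to the tethered aryl ketone and the indane wall of the catalyst should direct it to the Si face of the ketone, giving the (R)-configured tertiary ketol at C3.

**Step 8**
Reactants: 11 (3R)-3-hydroxy-7-(methoxymethoxy)-3-[4-(methoxymethoxy)-2-[(2-methylbut-3-yn-2-yl)oxy]phenyl]-5-[(2-methylbut-3-yn-2-yl)oxy]chroman-4-one
Product: 12 (3R)-3-hydroxy-7-(methoxymethoxy)-3-[4-(methoxymethoxy)-2-[(2-methylbut-3-en-2-yl)oxy]phenyl]-5-[(2-methylbut-3-en-2-yl)oxy]chroman-4-one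
Conditions: H2 (1 atm), Pd/CaCO3 poisoned with Pb(OAc)2, quinoline, EtOAc, 20 °C, stopped after two equivalents of H2; kept below 30 °C
Reagents that add atoms: none
Why: Lindlar-type semihydrogenation, in which the lead-poisoned palladium surface adds one H2 to each terminal alkyne and quinoline holds back further reduction of the vinyl groups, while the aryl ketone, the acetals and the tertiary ethers should stay intact.

**Step 9**
Reactants: 12 (3R)-3-hydroxy-7-(methoxymethoxy)-3-[4-(methoxymethoxy)-2-[(2-methylbut-3-en-2-yl)oxy]phenyl]-5-[(2-methylbut-3-en-2-yl)oxy]chroman-4-one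
Product: 14 (3R)-3,5-dihydroxy-3-[2-hydroxy-4-(methoxymethoxy)-3-(3-methylbut-2-en-1-yl)phenyl]-7-(methoxymethoxy)-6-(3-methylbut-2-en-1-yl)chroman-4-one, via ring A mono-rearranged ether 13 (not isolated)
Conditions: Eu(fod)3 (10 mol %; fod = 6,6,7,7,8,8,8-heptafluoro-2,2-dimethyl-3,5-octanedionate), degassed PhMe, 60 °C, then 115 °C (sealed tube), Ar
Reagents that add atoms: none
Why: Each aryl 1,1-dimethylallyl ether should undergo a concerted suprafacial [3,3] shift through a chair-like six-membered transition state in which the terminal CH2 bonds to the open ortho carbon while the O–CMe2 bond breaks, and the 2,4-cyclohexadienone so formed enolises to the phenol; the europium centre held between O4 and O5 should let the ring A ether go first (12 to 13) and the ring B ether follow on warming. The closest known reaction type is the aromatic Claisen rearrangement of aryl 1,1-dimethylallyl ethers to ortho-prenylphenols, run thermally or with Eu(fod)3. No ring is closed and no stereocentre is created, and the quaternary C3, which has no enolisable hydrogen, is not touched. The step needs regioselectivity, that is migration to C6 and to C3' and delivery of the linear 3-methylbut-2-enyl group; the substrate secures both, because the other ortho carbons C4a and C1' are fully substituted so that shifts to them give dienones that can only revert, whereas the dienones at C6 and C3' tautomerise irreversibly, and the allylic transposition inherent in the [3,3] shift turns the tertiary ether into the primary prenyl chain. The geminal methyl groups weaken the O–C bond enough for the shift to run at or below 115 °C, where the methoxymethyl ethers and the tertiary ketol should be stable.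

**Step 10**
Reactants: 14 (3R)-3,5-dihydroxy-3-[2-hydroxy-4-(methoxymethoxy)-3-(3-methylbut-2-en-1-yl)phenyl]-7-(methoxymethoxy)-6-(3-methylbut-2-en-1-yl)chroman-4-one
Product: 15 (3R)-3,5-dihydroxy-3-[2-methoxy-4-(methoxymethoxy)-3-(3-methylbut-2-en-1-yl)phenyl]-7-(methoxymethoxy)-6-(3-methylbut-2-en-1-yl)chroman-4-one
Conditions: MeI (1.3 equiv), K2CO3 (1.5 equiv), acetone, 23 to 40 °C
Reagents that add atoms: iodomethane, CI
Why: Williamson methylation of the only phenoxide that carbonate can generate freely, since the 5-hydroxyl is locked in the six-membered hydrogen bond to the C4 carbonyl and the 3-hydroxyl is a tertiary alcohol that carbonate does not deprotonate.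

**Step 11**
Reactants: 15 (3R)-3,5-dihydroxy-3-[2-methoxy-4-(methoxymethoxy)-3-(3-methylbut-2-en-1-yl)phenyl]-7-(methoxymethoxy)-6-(3-methylbut-2-en-1-yl)chroman-4-one
Product: 16 (3R)-3,5,7-trihydroxy-3-[4-hydroxy-2-methoxy-3-(3-methylbut-2-en-1-yl)phenyl]-6-(3-methylbut-2-en-1-yl)chroman-4-one
Conditions: 3 M aq HCl/MeOH (1:10), 40 °C, stopped at full conversion
Reagents that add atoms: none
Why: Acid-catalysed cleavage of the two aryl methoxymethyl acetals through the oxocarbenium ion, with methanol taking up the CH2OMe unit (transacetalisation); dilute acid at 40 °C should stay below the threshold for chroman formation at the prenyl groups and for ionisation of the 3-hydroxyl.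

**Compound list**
1 | 2,4,6-trihydroxybenzaldehyde | O=Cc1c(O)cc(O)cc1O | starting material
2 | 2,6-dihydroxy-4-(methoxymethoxy)benzaldehyde | O=Cc1c(O)cc(OCOC)cc1O | intermediate
3 | 3-chloro-3-methylbut-1-yne | C#CC(C)(C)Cl | starting material
4 | 2-hydroxy-4-(methoxymethoxy)-6-[(2-methylbut-3-yn-2-yl)oxy]benzaldehyde | O=Cc1c(O)cc(OCOC)cc1OC(C)(C)C#C | intermediate
5 | 2,4-dihydroxyacetophenone | CC(=O)c1ccc(O)cc1O | starting material
6 | 1-[2-hydroxy-4-(methoxymethoxy)phenyl]ethanone | CC(=O)c1ccc(OCOC)cc1O | intermediate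
7 | 1-[4-(methoxymethoxy)-2-[(2-methylbut-3-yn-2-yl)oxy]phenyl]ethanone | CC(=O)c1ccc(OCOC)cc1OC(C)(C)C#C | intermediate
8 | trimethyl[(1-{4-(methoxymethoxy)-2-[(2-methylbut-3-yn-2-yl)oxy]phenyl}ethenyl)oxy]silane (trimethylsilyl enol ether of 7) | C=C(O[Si](C)(C)C)c1ccc(OCOC)cc1OC(C)(C)C#C | intermediate
9 | 2-bromo-1-[4-(methoxymethoxy)-2-[(2-methylbut-3-yn-2-yl)oxy]phenyl]ethanone | BrCC(=O)c1ccc(OCOC)cc1OC(C)(C)C#C | intermediate
10 | 4-(methoxymethoxy)-2-[2-[4-(methoxymethoxy)-2-[(2-methylbut-3-yn-2-yl)oxy]phenyl]-2-oxoethoxy]-6-[(2-methylbut-3-yn-2-yl)oxy]benzaldehyde | O=Cc1c(OCC(=O)c2ccc(OCOC)cc2OC(C)(C)C#C)cc(OCOC)cc1OC(C)(C)C#C | intermediate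
11 | (3R)-3-hydroxy-7-(methoxymethoxy)-3-[4-(methoxymethoxy)-2-[(2-methylbut-3-yn-2-yl)oxy]phenyl]-5-[(2-methylbut-3-yn-2-yl)oxy]chroman-4-one | C#CC(C)(C)Oc1c([C@@]2(O)COc3cc(OCOC)cc(OC(C)(C)C#C)c3C2=O)ccc(OCOC)c1 | intermediate
12 | (3R)-3-hydroxy-7-(methoxymethoxy)-3-[4-(methoxymethoxy)-2-[(2-methylbut-3-en-2-yl)oxy]phenyl]-5-[(2-methylbut-3-en-2-yl)oxy]chroman-4-one | C=CC(C)(C)Oc1c([C@@]2(O)COc3cc(OCOC)cc(OC(C)(C)C=C)c3C2=O)ccc(OCOC)c1 | intermediate
13 | (3R)-3,5-dihydroxy-7-(methoxymethoxy)-3-[4-(methoxymethoxy)-2-[(2-methylbut-3-en-2-yl)oxy]phenyl]-6-(3-methylbut-2-en-1-yl)chroman-4-one | C=CC(C)(C)Oc1c([C@@]2(O)COc3cc(OCOC)c(CC=C(C)C)c(O)c3C2=O)ccc(OCOC)c1 | intermediate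
14 | (3R)-3,5-dihydroxy-3-[2-hydroxy-4-(methoxymethoxy)-3-(3-methylbut-2-en-1-yl)phenyl]-7-(methoxymethoxy)-6-(3-methylbut-2-en-1-yl)chroman-4-one | Oc1c([C@@]2(O)COc3cc(OCOC)c(CC=C(C)C)c(O)c3C2=O)ccc(OCOC)c1CC=C(C)C | intermediate
15 | (3R)-3,5-dihydroxy-3-[2-methoxy-4-(methoxymethoxy)-3-(3-methylbut-2-en-1-yl)phenyl]-7-(methoxymethoxy)-6-(3-methylbut-2-en-1-yl)chroman-4-one | COc1c([C@@]2(O)COc3cc(OCOC)c(CC=C(C)C)c(O)c3C2=O)ccc(OCOC)c1CC=C(C)C | intermediate
16 | (3R)-3,5,7-trihydroxy-3-[4-hydroxy-2-methoxy-3-(3-methylbut-2-en-1-yl)phenyl]-6-(3-methylbut-2-en-1-yl)chroman-4-one | COc1c([C@@]2(O)COc3cc(O)c(CC=C(C)C)c(O)c3C2=O)ccc(O)c1CC=C(C)C | target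

**Count**
Total steps: 11. Longest linear sequence: 9 steps (5 to 16 through steps 3, 4, 5, 6, 7, 8, 9, 10 and 11).

**Steps most likely to fail**

Step 7. The carbene may add only slowly to an aldehyde flanked by two ortho alkoxy groups, and the electron-rich, ortho-substituted ketone may be a sluggish acceptor. Base-mediated aldol condensation of the O–CH2–C(=O) unit onto the aldehyde may then take over, or the facial selectivity may be poor. The fallback sets out from 10 and returns at 11, and forms the C3–C4 bond by ketyl coupling instead of acyl anion addition. SmI2 (2.2 equiv) with t-BuOH in THF at −78 °C should close ring C by intramolecular pinacol coupling to racemic 7-(methoxymethoxy)-3-[4-(methoxymethoxy)-2-[(2-methylbut-3-yn-2-yl)oxy]phenyl]-5-[(2-methylbut-3-yn-2-yl)oxy]chromane-3,4-diol F1 (both C4 epimers serve, the cis-diol being expected to dominate). 2-Iodoxybenzoic acid in DMSO at 23 °C should oxidise only the secondary benzylic alcohol and give racemic 3-hydroxy-7-(methoxymethoxy)-3-[4-(methoxymethoxy)-2-[(2-methylbut-3-yn-2-yl)oxy]phenyl]-5-[(2-methylbut-3-yn-2-yl)oxy]chroman-4-one F2. Preparative chromatography on a cellulose tris(3,5-dimethylphenylcarbamate) phase then delivers 11, and the (3S)-3-hydroxy-7-(methoxymethoxy)-3-[4-(methoxymethoxy)-2-[(2-methylbut-3-yn-2-yl)oxy]phenyl]-5-[(2-methylbut-3-yn-2-yl)oxy]chroman-4-one F3 is set aside.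

Step 9. The tertiary allyl ethers may ionise and lose isoprene before the [3,3] shift, the ring B ether may migrate incompletely, or the freed phenols may add to the prenyl double bonds on prolonged heating. The fallback sets out from 12 and returns at 14, and uses primary allyl ethers, which cannot eliminate. Pd(PPh3)4 (zerovalent palladium, 5 mol %) and morpholine in THF at 23 °C take off both tertiary allyl groups to give (3R)-3,5-dihydroxy-3-[2-hydroxy-4-(methoxymethoxy)phenyl]-7-(methoxymethoxy)chroman-4-one F4, which is also what the failed step would leave behind and can be pooled with it. Allyl bromide and K2CO3 in DMF at 50 °C give (3R)-5-(allyloxy)-3-[2-(allyloxy)-4-(methoxymethoxy)phenyl]-3-hydroxy-7-(methoxymethoxy)chroman-4-one F5. Thermal Claisen rearrangement in N,N-diethylaniline at 190 °C moves both allyl groups to the same ortho carbons and gives (3R)-6-allyl-3-[3-allyl-2-hydroxy-4-(methoxymethoxy)phenyl]-3,5-dihydroxy-7-(methoxymethoxy)chroman-4-one F6. Cross-metathesis with 2-methylbut-2-ene and the second-generation Grubbs catalyst RuCl2(=CHPh)(H2IMes)(PCy3) in CH2Cl2 at 40 °C turns both allyl groups into prenyl groups and rejoins the route at 14.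

Step 11. Brønsted acid may promote addition of the ortho phenols to the prenyl double bonds (chroman formation) and ionisation of the tertiary benzylic 3-hydroxyl, leading to dehydration towards the isoflavone or loss of configuration. The fallback sets out from 15 and returns at 16, and avoids protic acid by a silyl relay. Et3SiOTf with 2,2'-bipyridyl in CH2Cl2 at 0 °C exchanges the aryl methoxymethyl acetals directly for silyl ethers and gives (3R)-3,5-dihydroxy-3-[2-methoxy-3-(3-methylbut-2-en-1-yl)-4-(triethylsilyloxy)phenyl]-6-(3-methylbut-2-en-1-yl)-7-(triethylsilyloxy)chroman-4-one F7. Any silyl group taken up at O3 or O5 falls off in the next operation. Bu4NF buffered with AcOH in THF at 0 °C then releases 16.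

**Further compounds**
F1 | step 7 | 7-(methoxymethoxy)-3-[4-(methoxymethoxy)-2-[(2-methylbut-3-yn-2-yl)oxy]phenyl]-5-[(2-methylbut-3-yn-2-yl)oxy]chromane-3,4-diol (racemic, C4 epimers) | C#CC(C)(C)Oc1cc(OCOC)ccc1C1(O)COc2cc(OCOC)cc(OC(C)(C)C#C)c2C1O
F2 | step 7 | racemic 3-hydroxy-7-(methoxymethoxy)-3-[4-(methoxymethoxy)-2-[(2-methylbut-3-yn-2-yl)oxy]phenyl]-5-[(2-methylbut-3-yn-2-yl)oxy]chroman-4-one | C#CC(C)(C)Oc1cc(OCOC)ccc1C1(O)COc2cc(OCOC)cc(OC(C)(C)C#C)c2C1=O
F3 | step 7 | (3S)-3-hydroxy-7-(methoxymethoxy)-3-[4-(methoxymethoxy)-2-[(2-methylbut-3-yn-2-yl)oxy]phenyl]-5-[(2-methylbut-3-yn-2-yl)oxy]chroman-4-one | C#CC(C)(C)Oc1c([C@]2(O)COc3cc(OCOC)cc(OC(C)(C)C#C)c3C2=O)ccc(OCOC)c1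
F4 | step 9 | (3R)-3,5-dihydroxy-3-[2-hydroxy-4-(methoxymethoxy)phenyl]-7-(methoxymethoxy)chroman-4-one | Oc1c([C@@]2(O)COc3cc(OCOC)cc(O)c3C2=O)ccc(OCOC)c1
F5 | step 9 | (3R)-5-(allyloxy)-3-[2-(allyloxy)-4-(methoxymethoxy)phenyl]-3-hydroxy-7-(methoxymethoxy)chroman-4-one | C=CCOc1c([C@@]2(O)COc3cc(OCOC)cc(OCC=C)c3C2=O)ccc(OCOC)c1
F6 | step 9 | (3R)-6-allyl-3-[3-allyl-2-hydroxy-4-(methoxymethoxy)phenyl]-3,5-dihydroxy-7-(methoxymethoxy)chroman-4-one | Oc1c([C@@]2(O)COc3cc(OCOC)c(CC=C)c(O)c3C2=O)ccc(OCOC)c1CC=C
F7 | step 11 | (3R)-3,5-dihydroxy-3-[2-methoxy-3-(3-methylbut-2-en-1-yl)-4-(triethylsilyloxy)phenyl]-6-(3-methylbut-2-en-1-yl)-7-(triethylsilyloxy)chroman-4-one | COc1c([C@@]2(O)COc3cc(O[Si](CC)(CC)CC)c(CC=C(C)C)c(O)c3C2=O)ccc(O[Si](CC)(CC)CC)c1CC=C(C)C
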